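## Retrosynthetic overview

1. The target (16) comes from desilylation of 15. Compound 15 comes from a redox-neutral, catalyst-controlled proton-transfer isomerisation of γ-hydroxybutenolide 14, which creates the anhydride and sets the ring stereocentre.
2. 14 comes from singlet-oxygen oxidation of the 3-substituted furan 12. The only ring is bought as the furan of 4 and is carried through furan → butenolide → anhydride, so no ring is built de novo.
3. 12 comes from B-alkyl Suzuki coupling of homofarnesyl borane 11 (farnesol 8 → farnesal 9 → tetraene 10) with the (Z)-α-iodoenal 7.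
4. 7 comes from α-iodination of enal 6. Compound 6 comes from Wittig homologation of 5, and 5 from an organocatalytic Mukaiyama aldol of acetaldehyde enolsilane 3 with furan-3-carbaldehyde 4, which sets the carbinol centre and installs the TES group.

Assumption: the free hydroxy anhydride as drawn is taken as the true, isolable structure. It is an isomer of the trans-paraconic acid lactone, so the OH is kept silylated until the last operation and 16 is handled only under non-basic, anhydrous conditions.

## Route

Step 1
Reactants: 1 tetrahydrofuran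
Product: 3 triethyl(vinyloxy)silane, via lithium ethenolate 2 (not isolated)
Conditions: n-BuLi, neat THF, 35 °C; then Et3SiCl, 0 °C; distillation
Reagents that add atoms: chlorotriethylsilane CC[Si](Cl)(CC)CC
Why: α-Lithiation of THF and [3+2] cycloreversion give ethene and the lithium enolate of acetaldehyde, which is trapped on oxygen (enolate O-silylation); no stereocentre is formed.

Step 2
Reactants: 4 furan-3-carbaldehyde; 3 triethyl(vinyloxy)silane
Product: 6 (2E,5R)-5-(furan-3-yl)-5-(triethylsilyloxy)pent-2-enal, via silyloxy aldehyde 5 (not isolated)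
Conditions: chiral IDPi (N-triflyl imidodiphosphorimidate from 3,3'-diaryl-BINOL, 1 mol%), 3 (1.5 equiv), toluene, −78 °C; then Ph3P=CHCHO (1.3 equiv), 70 °C
Reagents that add atoms: (triphenylphosphoranylidene)acetaldehyde O=CC=P(c1ccccc1)(c1ccccc1)c1ccccc1
Why: In this silylium-type, counteranion-directed Mukaiyama aldol (single aldolisation of an acetaldehyde enolsilane) the confined chiral anion pairs with the O-silylated aldehyde, and the catalyst antipode that leaves the Re face open gives the R carbinol with TES transferred to oxygen; the stabilised ylide then neutralises the acid and converts crude 5 into the E-enal (E-selective Wittig olefination).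

Step 3
Reactants: 6 (2E,5R)-5-(furan-3-yl)-5-(triethylsilyloxy)pent-2-enal
Product: 7 (2Z,5R)-5-(furan-3-yl)-2-iodo-5-(triethylsilyloxy)pent-2-enal
Conditions: I2, K2CO3, DMAP (20 mol%), THF/H2O, rt
Reagents that add atoms: iodine II
Why: In this Baylis–Hillman-type α-iodination, DMAP adds in conjugate fashion, the enolate is iodinated and DMAP is expelled, giving the thermodynamic Z-iodoenal (CHO trans to the CH2 group); the furan, the TES ether and the carbinol centre are untouched.

Step 4
Reactants: 8 (2E,6E)-farnesol
Product: 9 (2E,6E)-farnesal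
Conditions: TEMPO (10 mol%), PhI(OAc)2, CH2Cl2, rt
Reagents that add atoms: none
Why: The oxoammonium (TEMPO/PhI(OAc)2) oxidation of a primary allylic alcohol stops at the enal and does not isomerise the 2E alkene.

Step 5
Reactants: 9 (2E,6E)-farnesal
Product: 10 (3E,7E)-4,8,12-trimethyltrideca-1,3,7,11-tetraene
Conditions: Ph3PCH3Br, n-BuLi, THF, 0 °C to rt
Reagents that add atoms: methyltriphenylphosphonium bromide C[P+](c1ccccc1)(c1ccccc1)c1ccccc1.[Br-]
Why: Wittig methylenation of the enal gives the terminal diene with the existing E alkenes retained.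

Step 6
Reactants: 10 (3E,7E)-4,8,12-trimethyltrideca-1,3,7,11-tetraene; 7 (2Z,5R)-5-(furan-3-yl)-2-iodo-5-(triethylsilyloxy)pent-2-enal
Product: 12 (2E,5E,9E)-2-[(3R)-3-(furan-3-yl)-3-(triethylsilyloxy)propylidene]-6,10,14-trimethylpentadeca-5,9,13-trienal, via B-homofarnesyl-9-BBN 11 (not isolated)
Conditions: 10, 9-BBN (1.0 equiv), THF, 0 °C to rt; then 7, Pd(dppf)Cl2 (5 mol%), AsPh3, Cs2CO3, DMF/H2O, rt
Reagents that add atoms: none
Why: 9-BBN hydroborates only the monosubstituted alkene (anti-Markovnikov), and the B-alkyl Suzuki–Miyaura coupling replaces iodine with retention of geometry, so the chain ends cis to the CH2CH(OTES) arm and the enal is E.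

Step 7
Reactants: 12 (2E,5E,9E)-2-[(3R)-3-(furan-3-yl)-3-(triethylsilyloxy)propylidene]-6,10,14-trimethylpentadeca-5,9,13-trienal
Product: 14 (2E,5E,9E)-2-[(3R)-3-(2-hydroxy-5-oxo-2,5-dihydrofuran-3-yl)-3-(triethylsilyloxy)propylidene]-6,10,14-trimethylpentadeca-5,9,13-trienal (lactol epimers), via furan endoperoxide 13 (not isolated)
Conditions: O2, hν (visible), tetraphenylporphyrin, i-Pr2NEt, CH2Cl2, −78 °C, stopped at full furan consumption
Reagents that add atoms: dioxygen O=O
Why: At −78 °C singlet oxygen adds to the furan ([4+2] cycloaddition) much faster than it undergoes the ene reaction with trisubstituted alkenes, the enal is inert, and the hindered amine removes the less hindered bridgehead proton (Kornblum–DeLaMare fragmentation) to give the 4-substituted 5-hydroxybutenolide; the lactol epimers and any regioisomer converge on the same anhydride in step 8.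

Step 8
Reactants: 14 (2E,5E,9E)-2-[(3R)-3-(2-hydroxy-5-oxo-2,5-dihydrofuran-3-yl)-3-(triethylsilyloxy)propylidene]-6,10,14-trimethylpentadeca-5,9,13-trienal
Product: 16 target, via TES-protected target 15 (not isolated)
Conditions: 9-amino-9-deoxy-epi-quinine or -epi-quinidine 3,5-bis(trifluoromethyl)benzyl squaramide (10 mol%, whichever pseudo-enantiomer delivers 15), CH2Cl2 (0.02 M), 4 Å MS, −20 to 0 °C; then HF·pyridine (excess), THF, −20 to 0 °C; cold non-basic work-up
Reagents that add atoms: none
Why: Proposed new method: a catalytic asymmetric, redox-neutral prototropic isomerisation of a γ-hydroxybutenolide to a succinic anhydride, in which the quinuclidine nitrogen removes the doubly oxygen-activated ring C5–H (favoured over the exocyclic carbinol C–H because an aromatic 5-hydroxyfuran-2-olate results) while the squaramide binds the lactone carbonyl, the anion is reprotonated at the unsubstituted ring CH to the anhydride enolate, and the chiral ammonium then protonates the substituted enolate carbon on its Re face inside the squaramide-bound ion pair to set S; the process is downhill because an aldehyde-level carbon becomes an acyl carbon, the alkylsuccinic anhydride is too weakly acidic to be re-enolised by a tertiary amine so the new centre holds, the TES ether blocks amine-promoted lactonisation to the paraconic acid, and excess HF·pyridine first kills the base and then cleaves the TES ether; the closest known reaction types are cinchona-catalysed proton-transfer isomerisation of β,γ- to α,β-butenolides, amine–squaramide γ-deprotonation of 2(5H)-furanones in direct vinylogous aldol reactions, and the non-asymmetric base or thermal isomerisation of 5-hydroxyfuran-2(5H)-one to succinic anhydride.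

## Compound list

1 | tetrahydrofuran | C1CCOC1 | starting material
2 | lithium ethenolate (lithium enolate of acetaldehyde) | [Li+].[O-]C=C | intermediate
3 | triethyl(vinyloxy)silane | C=CO[Si](CC)(CC)CC | intermediate
4 | furan-3-carbaldehyde | O=Cc1ccoc1 | starting material
5 | (3R)-3-(furan-3-yl)-3-(triethylsilyloxy)propanal | O=CC[C@@H](O[Si](CC)(CC)CC)c1ccoc1 | intermediate
6 | (2E,5R)-5-(furan-3-yl)-5-(triethylsilyloxy)pent-2-enal | O=C/C=C/C[C@@H](O[Si](CC)(CC)CC)c1ccoc1 | intermediate
7 | (2Z,5R)-5-(furan-3-yl)-2-iodo-5-(triethylsilyloxy)pent-2-enal | O=C/C(I)=C/C[C@@H](O[Si](CC)(CC)CC)c1ccoc1 | intermediate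
8 | (2E,6E)-farnesol | CC(C)=CCC/C(C)=C/CC/C(C)=C/CO | starting material
9 | (2E,6E)-farnesal | CC(C)=CCC/C(C)=C/CC/C(C)=C/C=O | intermediate
10 | (3E,7E)-4,8,12-trimethyltrideca-1,3,7,11-tetraene | CC(C)=CCC/C(C)=C/CC/C(C)=C/C=C | intermediate
11 | 9-[(3E,7E)-4,8,12-trimethyltrideca-3,7,11-trien-1-yl]-9-borabicyclo[3.3.1]nonane | CC(C)=CCC/C(C)=C/CC/C(C)=C/CCB1C2CCCC1CCC2 | intermediate
12 | (2E,5E,9E)-2-[(3R)-3-(furan-3-yl)-3-(triethylsilyloxy)propylidene]-6,10,14-trimethylpentadeca-5,9,13-trienal | CC(C)=CCC/C(C)=C/CC/C(C)=C/CC/C(C=O)=C\C[C@@H](O[Si](CC)(CC)CC)c1ccoc1 | intermediate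
13 | 5-substituted 2,3,7-trioxabicyclo[2.2.1]hept-5-ene (furan endoperoxide of 12, bridgeheads undefined) | CC(C)=CCC/C(C)=C/CC/C(C)=C/CC/C(C=O)=C\C[C@@H](O[Si](CC)(CC)CC)C1=CC2OOC1O2 | intermediate
14 | (2E,5E,9E)-2-[(3R)-3-(2-hydroxy-5-oxo-2,5-dihydrofuran-3-yl)-3-(triethylsilyloxy)propylidene]-6,10,14-trimethylpentadeca-5,9,13-trienal (lactol carbon undefined) | CC(C)=CCC/C(C)=C/CC/C(C)=C/CC/C(C=O)=C\C[C@@H](O[Si](CC)(CC)CC)C1=CC(=O)OC1O | intermediate
15 | (2E,5E,9E)-2-[(3R)-3-[(3S)-2,5-dioxooxolan-3-yl]-3-(triethylsilyloxy)propylidene]-6,10,14-trimethylpentadeca-5,9,13-trienal | CC(C)=CCC/C(C)=C/CC/C(C)=C/CC/C(C=O)=C\C[C@@H](O[Si](CC)(CC)CC)[C@@H]1CC(=O)OC1=O | intermediate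
16 | (2E,5E,9E)-2-[(3R)-3-[(3S)-2,5-dioxooxolan-3-yl]-3-hydroxypropylidene]-6,10,14-trimethylpentadeca-5,9,13-trienal | CC(C)=CCC/C(C)=C/CC/C(C)=C/CC/C(C=O)=C\C[C@@H](O)[C@@H]1CC(=O)OC1=O | target

## Step count and risks

Total step count: 8.
Longest linear sequence: 6 (steps 1, 2, 3, 6, 7, 8).

**Step 8 (the proposed new step).**
- The catalyst may be tied up as the ammonium carboxylate of the ring-opened formylacrylic acid.
- That open form may isomerise to the E acid, which cannot re-close.
- The enolate may expel silanolate.
- The diastereomer ratio may be low in a mismatched case.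
- Freed 16 may lactonise to the paraconic acid.

The fallback uses known chemistry and sets out from 14. Dess–Martin periodinane (CH2Cl2, 0 °C) oxidises the lactol to the TES-protected maleic anhydride F1. Asymmetric hydrogenation of the anhydride C=C of F1 follows, with [Rh(cod)Cl]2, the bisphosphine–thiourea ligand ZhaoPhos (antipode chosen for S) and H2. The isolated trisubstituted alkenes are inert to this catalyst. The fallback comes back to the route at 15, which is desilylated with HF·pyridine as in step 8.

**Step 6.** The α-iodoenal is sensitive to base (deiodination, aldol chemistry, vinylogous loss of the δ-silyloxy group), and the aldehyde is exposed to borane residues. The fallback sets out from 7 and makes the C–C bond at the alcohol oxidation level. Luche reduction (NaBH4, CeCl3·7H2O, MeOH, −40 °C) gives the (Z)-2-iodoallylic alcohol F2. The same B-alkyl Suzuki coupling with 11, now on a robust vinyl iodide, gives the trisubstituted allylic alcohol F3. MnO2 in CH2Cl2 oxidises only the allylic alcohol, and the fallback comes back to the route at 12.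

**Step 2.** The furan is nucleophilic and acid-sensitive toward a very strong acid catalyst, the heteroaryl aldehyde is a weak electrophile, and crude 5 can eliminate during the Wittig stage. The fallback sets out from 4.
- Allylboration with allylboronic acid pinacol ester and (R)-TRIP phosphoric acid (5 mol%, toluene, −30 °C) gives the homoallylic pinacol borate F4.
- Work-up hydrolyses F4 to (1R)-1-(furan-3-yl)but-3-en-1-ol F5.
- Et3SiCl and imidazole give the TES ether F6.
- Cross metathesis of F6 with crotonaldehyde (second-generation Hoveyda–Grubbs catalyst, CH2Cl2, 40 °C) comes back to the route at 6.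

## Further compounds

F1 | step 8 | (2E,5E,9E)-2-[(3R)-3-(2,5-dioxo-2,5-dihydrofuran-3-yl)-3-(triethylsilyloxy)propylidene]-6,10,14-trimethylpentadeca-5,9,13-trienal | CC(C)=CCC/C(C)=C/CC/C(C)=C/CC/C(C=O)=C\C[C@@H](O[Si](CC)(CC)CC)C1=CC(=O)OC1=O
F2 | step 6 | (2Z,5R)-5-(furan-3-yl)-2-iodo-5-(triethylsilyloxy)pent-2-en-1-ol | OC/C(I)=C/C[C@@H](O[Si](CC)(CC)CC)c1ccoc1
F3 | step 6 | (2E,5E,9E)-2-[(3R)-3-(furan-3-yl)-3-(triethylsilyloxy)propylidene]-6,10,14-trimethylpentadeca-5,9,13-trien-1-ol | CC(C)=CCC/C(C)=C/CC/C(C)=C/CC/C(CO)=C\C[C@@H](O[Si](CC)(CC)CC)c1ccoc1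
F4 | step 2 | 2-{[(1R)-1-(furan-3-yl)but-3-en-1-yl]oxy}-4,4,5,5-tetramethyl-1,3,2-dioxaborolane | C=CC[C@@H](OB1OC(C)(C)C(C)(C)O1)c1ccoc1
F5 | step 2 | (1R)-1-(furan-3-yl)but-3-en-1-ol | C=CC[C@@H](O)c1ccoc1
F6 | step 2 | triethyl{[(1R)-1-(furan-3-yl)but-3-en-1-yl]oxy}silane | C=CC[C@@H](O[Si](CC)(CC)CC)c1ccoc1
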